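Ring D is the hexasubstituted benzene of the dihydrochalcone half (D1 C-acyl, D2 OH, D3 CH3, D4 OCH3, D5 CH2 bridge to flavone C8, D6 OH). Its methyl sits between a free hydroxyl and a methyl ether, so D3–D4 is read as the two carbons of 1-methoxypropyne and D2, D5, D6, D1 as C1, C2, C3, C4 of a cyclobutenone.
Last disconnections: the three O-benzyl groups (hydrogenolysis) and the D1–acyl bond (ester on the D2 hydroxyl, then ortho-Fries shift to the only free carbon of ring D).
Key disconnection: bonds D2–D3 and D4–D5, by Danheiser benzannulation of 3-benzyloxy-2-(flavon-8-ylmethyl)cyclobutenone with 1-methoxypropyne; ring D closes at D2–D1.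
The cyclobutenone is traced to a 3-(flavon-8-yl)propanoic acid. Its ketene adds ethoxyacetylene (2+2), hydrolysis gives the symmetric 2-substituted cyclobutane-1,3-dione, and O-benzylation leaves the side chain at C2. No C-alkylation of the parent dione is needed, and the acid comes from the 8-iodoflavone by Negishi coupling.
Ring order: flavone rings A, B and C are bought with 3-O-methylgalangin, the four-membered ring is built on the C8 side chain, and ring D is formed last.

Key step: step 9

Assumption: 3-O-methylgalangin, ethoxyacetylene (hexane solution) and (3-ethoxy-3-oxopropyl)zinc bromide (THF solution) are taken as catalogue items; the 3-methyl ether is chosen because alkylation of galangin does not dependably distinguish its 3-OH from its 7-OH.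
Notation: Fl = 5,7-bis(benzyloxy)-3-methoxy-4-oxo-2-phenyl-4H-chromen-8-yl. The target has no stereocentre; 13 and 17 are racemic and their stereocentres are erased later.

Step 1
Reactants: 1 chloroacetaldehyde dimethyl acetal
Product: 3 1-methoxyprop-1-yne, via sodium methoxyacetylide 2 (not isolated)
Conditions: NaNH2 (3.0 equiv), NH3(l), −33 °C; then MeI (1.0 equiv), −33 °C; NH3 evaporated, H2O, distillation
Reagents that add atoms: iodomethane, CI
Why: Base-induced double elimination (loss of MeOH and HCl) gives methoxyacetylene, which the third equivalent of amide holds as acetylide 2, and SN2 methylation of 2 at carbon is the standard one-pot entry to 1-alkoxy-1-alkynes.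

Step 2
Reactants: 4 3-O-methylgalangin
Product: 5 5,7-bis(benzyloxy)-3-methoxy-2-phenyl-4H-chromen-4-one (Fl–H)
Conditions: BnBr (3 equiv), K2CO3 (4 equiv), DMF, 70 °C
Reagents that add atoms: benzyl bromide, BrCc1ccccc1
Why: Williamson etherification, in which the 7-OH reacts first and warming with excess halide also overcomes the hydrogen bond of the 5-OH to the C4 carbonyl, while O3 already carries the methyl group that the target keeps.

Step 3
Reactants: 5 5,7-bis(benzyloxy)-3-methoxy-2-phenyl-4H-chromen-4-one
Product: 6 5,7-bis(benzyloxy)-8-iodo-3-methoxy-2-phenyl-4H-chromen-4-one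
Conditions: NIS (1.1 equiv), TFA (0.3 equiv), MeCN–CH2Cl2, 0 °C → rt, dark
Reagents that add atoms: N-iodosuccinimide, O=C1CCC(=O)N1I
Why: Electrophilic aromatic iodination of ring A, which in fully O-alkylated 5,7-dioxygenated flavones goes to C8, the position activated by O7 and O1 and less crowded than C6 between two benzyloxy groups, while ring B and the benzyl rings are far less electron-rich.

Step 4
Reactants: 6 5,7-bis(benzyloxy)-8-iodo-3-methoxy-2-phenyl-4H-chromen-4-one; 7 (3-ethoxy-3-oxopropyl)zinc bromide
Product: 8 ethyl 3-Fl-propanoate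
Conditions: 7 (1.8 equiv, 0.5 M in THF), Pd(OAc)2 (5 mol %), SPhos (10 mol %), THF, 50 °C
Reagents that add atoms: none
Why: Negishi coupling, in which oxidative addition of the carbon–iodine bond to zerovalent palladium bearing the bulky biarylphosphine, transmetalation from the alkylzinc and fast reductive elimination form the C8–CH2 bond, and the organozinc adds neither to the chromone carbonyl nor to the ester.

Step 5
Reactants: 8 ethyl 3-Fl-propanoate
Product: 9 3-Fl-propanoic acid
Conditions: LiOH·H2O (3 equiv), THF–H2O, rt; then 1 M HCl to pH 3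
Reagents that add atoms: lithium hydroxide, [Li+].[OH-]
Why: Saponification of an unhindered ethyl ester at room temperature, under which ring C of the 3-methoxyflavone is not opened, followed by acidification.

Step 6
Reactants: 9 3-Fl-propanoic acid; 10 ethoxyacetylene
Product: 13 (±)-3-ethoxy-4-(Fl-methyl)cyclobut-2-en-1-one, via acid chloride 11 (not isolated), via alkylketene 12 (not isolated)
Conditions: (COCl)2 (1.5 equiv), DMF (cat.), CH2Cl2, 0 °C → rt, evaporate; then slow addition to 10 (5 equiv), Et3N (1.3 equiv), Et2O–CH2Cl2, 0 °C → rt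
Reagents that add atoms: none
Why: Acid chloride formation and dehydrochlorination give alkylketene 12, which is trapped in a polar ketene–ynol ether (2+2) cycloaddition where the unsubstituted nucleophilic alkyne carbon bonds to the ketene carbonyl carbon, so the side chain lands on the sp3 carbon C4 (racemic, erased in step 7), and slow addition into excess alkyne holds back ketene dimerization.

Step 7
Reactants: 13 (±)-3-ethoxy-4-(Fl-methyl)cyclobut-2-en-1-one
Product: 14 3-hydroxy-2-(Fl-methyl)cyclobut-2-en-1-one (enol form of 2-(Fl-methyl)cyclobutane-1,3-dione)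
Conditions: 1 M aq HCl, THF, 0 °C → rt
Reagents that add atoms: water, O
Why: Acid hydrolysis of a vinylogous ester by addition–elimination at C3, after which the 1,3-dione enolizes toward the substituted carbon, removing the stereocentre and making the two oxygens equivalent.

Step 8
Reactants: 14 3-hydroxy-2-(Fl-methyl)cyclobut-2-en-1-one
Product: 15 3-benzyloxy-2-(Fl-methyl)cyclobut-2-en-1-one
Conditions: BnOH (1.2 equiv), PPh3 (1.3 equiv), DIAD (1.3 equiv), THF, 0 °C → rt
Reagents that add atoms: benzyl alcohol, OCc1ccccc1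
Why: Mitsunobu O-alkylation of a strongly acidic vinylogous acid, in which either equivalent oxygen gives the same 2-substituted vinylogous ester and the neutral medium avoids both C-benzylation at C2 and retro-Claisen cleavage of the strained dione.

Step 9
Reactants: 15 3-benzyloxy-2-(Fl-methyl)cyclobut-2-en-1-one; 3 1-methoxyprop-1-yne
Product: 20 5-benzyloxy-4-(Fl-methyl)-3-methoxy-2-methylphenol, via vinylketene 16 (not isolated), via alkenylcyclobutenone 17 (not isolated), via dienylketene 18 (not isolated), via cyclohexadienone 19 (not isolated)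
Conditions: 3 (5 equiv), toluene (0.3 M), sealed tube, 150 °C
Reagents that add atoms: none
Why: Danheiser benzannulation: on heating, the C1–C4 bond of 15 breaks in a reversible conrotatory four-electron electrocyclic opening to vinylketene 16, whose small equilibrium share is drained by the excess of electron-rich alkyne 3. The ketene C=C of 16 adds 3 in a polar (2+2) cycloaddition in which the nucleophilic methyl-bearing alkyne carbon attacks the ketene carbonyl carbon (bond D2–D3) and the oxygen-bearing alkyne carbon closes onto the ketene alpha carbon (bond D4–D5) to give 17; this polarity match is the one regiochemical demand of the step, it is secured by the donor oxygen of 3, and it places the methyl between OH and OCH3. 17 reopens by a second four-electron electrocyclic reaction to dienylketene 18, ring D closes by disrotatory six-electron electrocyclization between the ketene carbon and the terminal CH2 (bond D2–D1), and dienone 19 tautomerizes irreversibly to phenol 20. The closest known reaction is the benzannulation of 2,3-dialkylcyclobutenones with 1-alkoxyalkynes to resorcinol monoethers; the 3-alkoxy group of 15 slows the first opening through vinylogous-ester stabilization, but intermediate 17 of every such reaction and the squarate-derived cyclobutenones are themselves 3-alkoxycyclobutenones that open thermally, so a higher temperature is planned and not a different mechanism. No stereocentre remains in 20 because the quaternary carbon of 17 is lost; the O-methyl group of 3 has no beta hydrogen and so cannot fragment by retro-ene reaction at this temperature; and the tetrasubstituted C2=C3 bond and the benzyl ethers of the flavone offer no thermal pathway with either partner.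

Step 10
Reactants: 20 5-benzyloxy-4-(Fl-methyl)-3-methoxy-2-methylphenol; 21 3-phenylpropanoyl chloride
Product: 22 5-benzyloxy-4-(Fl-methyl)-3-methoxy-2-methylphenyl 3-phenylpropanoate
Conditions: 21 (1.3 equiv), Et3N (2 equiv), DMAP (10 mol %), CH2Cl2, 0 °C → rt
Reagents that add atoms: none
Why: DMAP-catalysed O-acylation of the only free hydroxyl group of 20 by an acid chloride, with no other nucleophilic site in the molecule.

Step 11
Reactants: 22 5-benzyloxy-4-(Fl-methyl)-3-methoxy-2-methylphenyl 3-phenylpropanoate
Product: 23 1-[6-benzyloxy-5-(Fl-methyl)-2-hydroxy-4-methoxy-3-methylphenyl]-3-phenylpropan-1-one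
Conditions: TiCl4 (2.5 equiv), CH2Cl2, −20 °C → rt; then ice-water
Reagents that add atoms: none
Why: Lewis acid ortho-Fries rearrangement, in which TiCl4 on the ester releases an acylium–titanium phenoxide pair that recombines at D1, the only unsubstituted carbon of the phloroglucinol-type ring D and far more nucleophilic than C6 of the carbonyl-deactivated ring A, the product being held as a six-membered titanium chelate; the photochemical variant is not used because the 3-methoxyflavone absorbs the light and has photochemistry of its own.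

Step 12
Reactants: 23 1-[6-benzyloxy-5-(Fl-methyl)-2-hydroxy-4-methoxy-3-methylphenyl]-3-phenylpropan-1-one
Product: 24 8-{[2,4-dihydroxy-6-methoxy-5-methyl-3-(3-phenylpropanoyl)phenyl]methyl}-5,7-dihydroxy-3-methoxy-2-phenyl-4H-chromen-4-one (target)
Conditions: H2 (1 atm), Pd/C (10 wt %), EtOAc–MeOH, rt
Reagents that add atoms: none
Why: Catalytic hydrogenolysis of three aryl benzyl ethers, under which the doubly hydrogen-bonded aryl ketone, the tetrasubstituted C2=C3 bond, the diarylmethane bridge and both methyl ethers should stay untouched in neutral solvent, and any material that lost a benzyl group in step 11 converges here.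

Compound list
1 | chloroacetaldehyde dimethyl acetal (2-chloro-1,1-dimethoxyethane) | COC(CCl)OC | starting material
2 | sodium methoxyacetylide | [Na+].[C-]#COC | intermediate
3 | 1-methoxyprop-1-yne | CC#COC | intermediate
4 | 3-O-methylgalangin (5,7-dihydroxy-3-methoxy-2-phenyl-4H-chromen-4-one) | COc1c(-c2ccccc2)oc2cc(O)cc(O)c2c1=O | starting material
5 | 5,7-bis(benzyloxy)-3-methoxy-2-phenyl-4H-chromen-4-one | COc1c(-c2ccccc2)oc2cc(OCc3ccccc3)cc(OCc3ccccc3)c2c1=O | intermediate
6 | 5,7-bis(benzyloxy)-8-iodo-3-methoxy-2-phenyl-4H-chromen-4-one | Ic1c(OCc2ccccc2)cc(OCc2ccccc2)c2c(=O)c(OC)c(-c3ccccc3)oc12 | intermediate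
7 | (3-ethoxy-3-oxopropyl)zinc bromide | CCOC(=O)CC[Zn]Br | starting material
8 | ethyl 3-[5,7-bis(benzyloxy)-3-methoxy-4-oxo-2-phenyl-4H-chromen-8-yl]propanoate | CCOC(=O)CCc1c(OCc2ccccc2)cc(OCc2ccccc2)c2c(=O)c(OC)c(-c3ccccc3)oc12 | intermediate
9 | 3-[5,7-bis(benzyloxy)-3-methoxy-4-oxo-2-phenyl-4H-chromen-8-yl]propanoic acid | OC(=O)CCc1c(OCc2ccccc2)cc(OCc2ccccc2)c2c(=O)c(OC)c(-c3ccccc3)oc12 | intermediate
10 | ethoxyacetylene | C#COCC | starting material
11 | 3-Fl-propanoyl chloride | ClC(=O)CCc1c(OCc2ccccc2)cc(OCc2ccccc2)c2c(=O)c(OC)c(-c3ccccc3)oc12 | intermediate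
12 | 3-Fl-prop-1-en-1-one (Fl-methylketene) | O=C=CCc1c(OCc2ccccc2)cc(OCc2ccccc2)c2c(=O)c(OC)c(-c3ccccc3)oc12 | intermediate
13 | 3-ethoxy-4-(Fl-methyl)cyclobut-2-en-1-one (racemic) | CCOC1=CC(=O)C1Cc1c(OCc2ccccc2)cc(OCc2ccccc2)c2c(=O)c(OC)c(-c3ccccc3)oc12 | intermediate
14 | 3-hydroxy-2-(Fl-methyl)cyclobut-2-en-1-one | O=C1CC(O)=C1Cc1c(OCc2ccccc2)cc(OCc2ccccc2)c2c(=O)c(OC)c(-c3ccccc3)oc12 | intermediate
15 | 3-benzyloxy-2-(Fl-methyl)cyclobut-2-en-1-one | O=C1CC(OCc2ccccc2)=C1Cc1c(OCc2ccccc2)cc(OCc2ccccc2)c2c(=O)c(OC)c(-c3ccccc3)oc12 | intermediate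
16 | 3-benzyloxy-2-(Fl-methyl)buta-1,3-dien-1-one (vinylketene) | O=C=C(Cc1c(OCc2ccccc2)cc(OCc2ccccc2)c2c(=O)c(OC)c(-c3ccccc3)oc12)C(=C)OCc1ccccc1 | intermediate
17 | 4-[1-(benzyloxy)ethenyl]-4-(Fl-methyl)-3-methoxy-2-methylcyclobut-2-en-1-one (racemic) | O=C1C(C)=C(OC)C1(Cc1c(OCc2ccccc2)cc(OCc2ccccc2)c2c(=O)c(OC)c(-c3ccccc3)oc12)C(=C)OCc1ccccc1 | intermediate
18 | 5-benzyloxy-4-(Fl-methyl)-3-methoxy-2-methylhexa-1,3,5-trien-1-one, ketenyl and alkenyl groups cis on C3=C4 | O=C=C(C)/C(OC)=C(/Cc1c(OCc2ccccc2)cc(OCc2ccccc2)c2c(=O)c(OC)c(-c3ccccc3)oc12)C(=C)OCc1ccccc1 | intermediate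
19 | 5-benzyloxy-4-(Fl-methyl)-3-methoxy-2-methylcyclohexa-2,4-dien-1-one | O=C1CC(OCc2ccccc2)=C(Cc2c(OCc3ccccc3)cc(OCc3ccccc3)c3c(=O)c(OC)c(-c4ccccc4)oc23)C(OC)=C1C | intermediate
20 | 8-[(6-benzyloxy-4-hydroxy-2-methoxy-3-methylphenyl)methyl]-5,7-bis(benzyloxy)-3-methoxy-2-phenyl-4H-chromen-4-one | COc1c(C)c(O)cc(OCc2ccccc2)c1Cc1c(OCc2ccccc2)cc(OCc2ccccc2)c2c(=O)c(OC)c(-c3ccccc3)oc12 | intermediate
21 | 3-phenylpropanoyl chloride | O=C(Cl)CCc1ccccc1 | starting material
22 | 5-benzyloxy-4-(Fl-methyl)-3-methoxy-2-methylphenyl 3-phenylpropanoate | COc1c(C)c(OC(=O)CCc2ccccc2)cc(OCc2ccccc2)c1Cc1c(OCc2ccccc2)cc(OCc2ccccc2)c2c(=O)c(OC)c(-c3ccccc3)oc12 | intermediate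
23 | 1-[6-benzyloxy-5-(Fl-methyl)-2-hydroxy-4-methoxy-3-methylphenyl]-3-phenylpropan-1-one | COc1c(C)c(O)c(C(=O)CCc2ccccc2)c(OCc2ccccc2)c1Cc1c(OCc2ccccc2)cc(OCc2ccccc2)c2c(=O)c(OC)c(-c3ccccc3)oc12 | intermediate
24 | 8-{[2,4-dihydroxy-6-methoxy-5-methyl-3-(3-phenylpropanoyl)phenyl]methyl}-5,7-dihydroxy-3-methoxy-2-phenyl-4H-chromen-4-one | COc1c(C)c(O)c(C(=O)CCc2ccccc2)c(O)c1Cc1c(O)cc(O)c2c(=O)c(OC)c(-c3ccccc3)oc12 | target

Total step count: 12. Longest linear sequence: 11 steps (steps 2 to 12, from 3-O-methylgalangin); step 1 is a one-step side branch.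

Steps most likely to fail

1. Step 9.
- Risk: the vinylogous-ester stabilization of 15 may slow the first ring opening. At the temperature then needed, acylation of the product phenol by the ketene, ketene self-condensation and thermal loss of the volatile alkyne could outrun the (2+2) capture.
- Fallback: ring D is brought in preformed and the bridge is made by quinone methide alkylation. It sets out from 4 and 21 and comes back at 24.
- Friedel–Crafts acylation of purchased 2-methylphloroglucinol with 21 (AlCl3, CH2Cl2–PhNO2) should give 3-phenyl-1-(2,4,6-trihydroxy-3-methylphenyl)propan-1-one F1, the two free ring positions being equivalent.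
- Methylation of its only non-chelated hydroxyl, para to the ketone (Me2SO4, one equivalent, K2CO3, acetone), should give 1-(2,6-dihydroxy-4-methoxy-3-methylphenyl)-3-phenylpropan-1-one F2, whose single free ring carbon is D5.
- Mannich aminomethylation of 4 (aqueous HCHO, Me2NH, EtOH), which in 5,7-dihydroxyflavones favours C8, should give 8-[(dimethylamino)methyl]-5,7-dihydroxy-3-methoxy-2-phenyl-4H-chromen-4-one F3.
- Heating F3 with excess F2 in dioxane should expel the amine to 5-hydroxy-3-methoxy-8-methylidene-2-phenyl-4H-chromene-4,7(8H)-dione F4. This ortho-quinone methide is attacked by D5 of F2 and rearomatizes to 24 without protecting groups.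

2. Step 11.
- Risk: the Lewis acid may strip benzyl groups (peri to the C4 carbonyl, ortho to the new ketone) with re-benzylation on carbon, may cleave the electron-rich diarylmethane bridge by ipso attack, or may allow intermolecular acyl transfer.
- Fallback: the acyl group is built by one-carbon formylation and carbonyl addition instead of acyl migration. It sets out from 20 and comes back at 23.
- Ortho-specific Casnati–Skattebøl formylation of 20 (MgCl2, Et3N, paraformaldehyde, MeCN, reflux) should give 6-benzyloxy-5-(Fl-methyl)-2-hydroxy-4-methoxy-3-methylbenzaldehyde F5.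
- Grignard addition of (2-phenylethyl)magnesium bromide (2.2 equiv, THF, −78 °C), at which temperature the aldehyde reacts much faster than the vinylogous-ester carbonyl of the chromone, should give racemic 1-[6-benzyloxy-5-(Fl-methyl)-2-hydroxy-4-methoxy-3-methylphenyl]-3-phenylpropan-1-ol F6.
- Oxidation of this benzylic alcohol with MnO2 in CH2Cl2 should give 23.

3. Step 6.
- Risk: dimerization or amine-induced oligomerization of the monoalkylketene may be faster than its capture, and the ammonium salt may consume the acid-sensitive ynol ether.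
- Fallback: a keteniminium salt, which does not dimerize, replaces the ketene. It sets out from 9 by way of 11 and comes back at 13.
- Treating 11 with Me2NH (2 equiv, THF) should give N,N-dimethyl-3-Fl-propanamide F7.
- Tf2O and 2,4,6-collidine in CH2Cl2 should convert it into N-(3-Fl-prop-1-en-1-ylidene)-N-methylmethanaminium triflate F8.
- This salt should add 10 in a keteniminium–alkyne (2+2) cycloaddition with the same polarity as in step 6, giving racemic N-[3-ethoxy-4-(Fl-methyl)cyclobut-2-en-1-ylidene]-N-methylmethanaminium triflate F9.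
- Mild aqueous hydrolysis of the iminium group should give 13.

Further compounds
F1 | step 9 | 3-phenyl-1-(2,4,6-trihydroxy-3-methylphenyl)propan-1-one | Cc1c(O)cc(O)c(C(=O)CCc2ccccc2)c1O
F2 | step 9 | 1-(2,6-dihydroxy-4-methoxy-3-methylphenyl)-3-phenylpropan-1-one | COc1cc(O)c(C(=O)CCc2ccccc2)c(O)c1C
F3 | step 9 | 8-[(dimethylamino)methyl]-5,7-dihydroxy-3-methoxy-2-phenyl-4H-chromen-4-one | CN(C)Cc1c(O)cc(O)c2c(=O)c(OC)c(-c3ccccc3)oc12
F4 | step 9 | 5-hydroxy-3-methoxy-8-methylidene-2-phenyl-4H-chromene-4,7(8H)-dione | C=C1C(=O)C=C(O)C2=C1OC(-c1ccccc1)=C(OC)C2=O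
F5 | step 11 | 6-benzyloxy-5-(Fl-methyl)-2-hydroxy-4-methoxy-3-methylbenzaldehyde | COc1c(C)c(O)c(C=O)c(OCc2ccccc2)c1Cc1c(OCc2ccccc2)cc(OCc2ccccc2)c2c(=O)c(OC)c(-c3ccccc3)oc12
F6 | step 11 | 1-[6-benzyloxy-5-(Fl-methyl)-2-hydroxy-4-methoxy-3-methylphenyl]-3-phenylpropan-1-ol (racemic) | COc1c(C)c(O)c(C(O)CCc2ccccc2)c(OCc2ccccc2)c1Cc1c(OCc2ccccc2)cc(OCc2ccccc2)c2c(=O)c(OC)c(-c3ccccc3)oc12
F7 | step 6 | N,N-dimethyl-3-Fl-propanamide | CN(C)C(=O)CCc1c(OCc2ccccc2)cc(OCc2ccccc2)c2c(=O)c(OC)c(-c3ccccc3)oc12
F8 | step 6 | N-(3-Fl-prop-1-en-1-ylidene)-N-methylmethanaminium triflate | C[N+](C)=C=CCc1c(OCc2ccccc2)cc(OCc2ccccc2)c2c(=O)c(OC)c(-c3ccccc3)oc12.[O-]S(=O)(=O)C(F)(F)F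
F9 | step 6 | N-[3-ethoxy-4-(Fl-methyl)cyclobut-2-en-1-ylidene]-N-methylmethanaminium triflate (racemic) | CCOC1=CC(=[N+](C)C)C1Cc1c(OCc2ccccc2)cc(OCc2ccccc2)c2c(=O)c(OC)c(-c3ccccc3)oc12.[O-]S(=O)(=O)C(F)(F)F
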